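**Plan**

- Retrosynthesis: remove three benzyl ethers; take the C3–OH of the dimethylchroman back to a prochiral chroman-3-one; undo two 1,2-aryl shifts of ring B, one at C4–C4a of the chromanone and one at C3–C1' of the isoflavone, to reach a chalcone that carries a 2,2-dimethyl-3-methylene-2,3-dihydrobenzofuran; cut the chalcone C=C (aldol), the dihydrofuran C3–C3a bond (reductive Heck) and the O–CMe2 bond (propargylation).
- Enabling feature: ring B is bonded to a CH2 (pyran C4) next to the oxygenated C3, and to pyrone C3 next to the oxygenated C2. Both are aryl–C–C(O) units, the signature of an oxidative 1,2-aryl shift. The migrating ring-B carbon of the pyran side (C3') lies between the O-bearing C2' and C4'.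
- Forward order: ring B (bought) → five-membered dihydrofuran → chalcone → in one operation, expansion of the dihydrofuran to the six-membered chromanone ring, aryl shift to the isoflavone skeleton and closure of the γ-pyrone.
- Regiochemistry (4'-O in the ring, 2'-OH free) comes from selective alkylation of the non-chelated 4-OH of 2,4-dihydroxy-3-iodobenzaldehyde.
- Stereochemistry: the single stereocentre, C3 of the chroman, is (S) as drawn. It is set by reagent control in a Corey–Bakshi–Shibata reduction with the (R)-catalyst; no later step can epimerise it.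

Key step: step 7

**Route**

Step 1
Reactants: 1 2,4-dihydroxybenzaldehyde
Product: 2 2,4-dihydroxy-3-iodobenzaldehyde
Conditions: I2 (0.4 equiv), HIO3 (0.2 equiv), EtOH/H2O, 35 °C
Reagents that add atoms: iodine II; iodic acid OI(=O)=O
Why: Electrophilic aromatic iodination should go to C3, the only position ortho to both hydroxyls, as is usual for the analogous 2,4-dihydroxyacetophenone under these conditions; any 5-iodo isomer is to be removed by crystallisation.

Step 2
Reactants: 2 2,4-dihydroxy-3-iodobenzaldehyde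
Product: 3 2-hydroxy-3-iodo-4-[(2-methylbut-3-yn-2-yl)oxy]benzaldehyde
Conditions: 3-chloro-3-methylbut-1-yne, K2CO3, KI, CuI (cat.), acetone, 55 °C
Reagents that add atoms: 3-chloro-3-methylbut-1-yne CC(C)(Cl)C#C
Why: Copper-catalysed propargylic O-alkylation should occur at the more acidic 4-OH para to the aldehyde, because the 2-OH is held in a hydrogen bond to the formyl group; this fixes which oxygen ends up in the pyran ring.

Step 3
Reactants: 3 2-hydroxy-3-iodo-4-[(2-methylbut-3-yn-2-yl)oxy]benzaldehyde
Product: 4 2-(benzyloxy)-3-iodo-4-[(2-methylbut-3-yn-2-yl)oxy]benzaldehyde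
Conditions: BnBr, K2CO3, DMF, 50 °C
Reagents that add atoms: benzyl bromide BrCc1ccccc1
Why: Williamson etherification of the remaining chelated phenol under more forcing conditions; alkyne, aryl iodide and aldehyde are inert to carbonate.

Step 4
Reactants: 4 2-(benzyloxy)-3-iodo-4-[(2-methylbut-3-yn-2-yl)oxy]benzaldehyde
Product: 5 4-(benzyloxy)-2,2-dimethyl-3-methylidene-2,3-dihydro-1-benzofuran-5-carbaldehyde
Conditions: Pd(OAc)2 (5 mol%), PPh3, HCO2Na, n-Bu4NCl, DMF, 70 °C
Reagents that add atoms: none
Why: Reductive Heck cyclisation (oxidative addition into C–I, 5-exo-dig syn-carbopalladation, formate-derived hydride and C–H reductive elimination) should give the exocyclic alkene, which cannot isomerise to a benzofuran because C2 is quaternary.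

Step 5
Reactants: 6 1-(2,4,6-trihydroxyphenyl)ethan-1-one
Product: 7 1-[2,4-bis(benzyloxy)-6-hydroxyphenyl]ethan-1-one
Conditions: BnBr (2.1 equiv), K2CO3, DMF, rt
Reagents that add atoms: benzyl bromide BrCc1ccccc1
Why: Williamson etherification of the two free phenols; the hydroxyl hydrogen-bonded to the acetyl group reacts last and should remain.

Step 6
Reactants: 5 4-(benzyloxy)-2,2-dimethyl-3-methylidene-2,3-dihydro-1-benzofuran-5-carbaldehyde; 7 1-[2,4-bis(benzyloxy)-6-hydroxyphenyl]ethan-1-one
Product: 8 (E)-3-[4-(benzyloxy)-2,2-dimethyl-3-methylidene-2,3-dihydro-1-benzofuran-5-yl]-1-[2,4-bis(benzyloxy)-6-hydroxyphenyl]prop-2-en-1-one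
Conditions: KOH, EtOH, rt
Reagents that add atoms: none
Why: Claisen–Schmidt condensation (aldol addition, then E1cB loss of water) should give the (E)-enone; the exocyclic styrene and the benzyl ethers are stable to base, and the chelated 2'-OH disfavours flavanone closure.

Step 7
Reactants: 8 (E)-3-[4-(benzyloxy)-2,2-dimethyl-3-methylidene-2,3-dihydro-1-benzofuran-5-yl]-1-[2,4-bis(benzyloxy)-6-hydroxyphenyl]prop-2-en-1-one
Product: 11 5,7-bis(benzyloxy)-3-[5-(benzyloxy)-2,2-dimethyl-3-oxo-3,4-dihydro-2H-chromen-6-yl]-4H-chromen-4-one, via ring-expanded chalcone ketal 9 (not isolated), via bis-acetal 10 (not isolated)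
Conditions: Tl(NO3)3·3H2O (2.3 equiv), MeOH/CH(OMe)3, rt; filter; then 10% aq HCl, 60 °C
Reagents that add atoms: water O (the ketone oxygen of 11); methanol CO (the methoxy groups of 9 and 10 only)
Why: Tl(III) adds to the terminal carbon of the electron-rich exocyclic alkene with methanol at C3 (Markovnikov oxythallation), and the ring-B carbon C3a then shifts from C3 to that CH2 as Tl(I) leaves, so the methylene carbon is inserted between the arene and C3 and the C3 oxocarbenium ion is caught as the dimethyl ketal 9; a second equivalent oxythallates the enone, the same ring B migrates from Cβ to Cα to give the β-keto acetal 10, and aqueous HCl then closes the pyrone and hydrolyses the ketal to 11. The closest known reaction type is the thallium(III) nitrate oxidative rearrangement of arylalkenes, known both as a ring expansion of 1-methylenebenzocycloalkenes to β-benzocycloalkanones and as the 2'-hydroxychalcone-to-isoflavone synthesis; here both are asked of one substrate in one operation. The six-membered oxygen ring is closed by ring expansion of the dihydrofuran through a bridged phenonium (spirocyclopropane) transition state and not by a cyclisation, and the γ-pyrone closes by 6-exo-trig attack of the A-ring phenol on the acetal-derived oxocarbenium ion followed by loss of methanol. No stereocentre is set: the CH centre of 10 disappears on pyrone formation and C3 of the chromanone is left prochiral for step 8. The step needs aryl (not C2-alkyl) migration in the ring expansion and aryl migration (not aurone formation) in the chalcone, and both are secured by ring B, whose migrating carbons lie ortho or para to two ether oxygens while C2 carries an inductively deactivating oxygen. Benzyl ethers and the chelated A-ring phenol should tolerate Tl(NO3)3 in methanol, and the O–CMe2 bond made in step 2 is never broken, so the ring oxygen stays on C4'.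

Step 8
Reactants: 11 5,7-bis(benzyloxy)-3-[5-(benzyloxy)-2,2-dimethyl-3-oxo-3,4-dihydro-2H-chromen-6-yl]-4H-chromen-4-one
Product: 12 5,7-bis(benzyloxy)-3-[(3S)-5-(benzyloxy)-3-hydroxy-2,2-dimethyl-3,4-dihydro-2H-chromen-6-yl]-4H-chromen-4-one
Conditions: (R)-2-methyl-CBS-oxazaborolidine (0.2 equiv), BH3·SMe2 (0.7 equiv), THF, −20 °C; MeOH quench
Reagents that add atoms: none
Why: Corey–Bakshi–Shibata reduction: the ketone binds the catalyst with the quaternary C2 as the large group and the CH2 as the small one, so the (R)-catalyst should deliver hydride to the face that gives the (S)-alcohol, while the vinylogous-ester carbonyl of the pyrone is too unreactive to compete at −20 °C.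

Step 9
Reactants: 12 5,7-bis(benzyloxy)-3-[(3S)-5-(benzyloxy)-3-hydroxy-2,2-dimethyl-3,4-dihydro-2H-chromen-6-yl]-4H-chromen-4-one
Product: 13 5,7-dihydroxy-3-[(3S)-3,5-dihydroxy-2,2-dimethyl-3,4-dihydro-2H-chromen-6-yl]-4H-chromen-4-one (target)
Conditions: H2 (1 atm), 10% Pd/C, THF/MeOH, rt, stopped at full debenzylation
Reagents that add atoms: none
Why: Catalytic hydrogenolysis should cleave the three benzyl ethers while the isoflavone C2=C3 bond and the secondary alcohol survive at 1 atm and room temperature, and the stereocentre is not touched.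

**Compound list**

1 | 2,4-dihydroxybenzaldehyde | O=Cc1ccc(O)cc1O | starting material
2 | 2,4-dihydroxy-3-iodobenzaldehyde | O=Cc1ccc(O)c(I)c1O | intermediate
3 | 2-hydroxy-3-iodo-4-[(2-methylbut-3-yn-2-yl)oxy]benzaldehyde | O=Cc1ccc(OC(C)(C)C#C)c(I)c1O | intermediate
4 | 2-(benzyloxy)-3-iodo-4-[(2-methylbut-3-yn-2-yl)oxy]benzaldehyde | O=Cc1ccc(OC(C)(C)C#C)c(I)c1OCc1ccccc1 | intermediate
5 | 4-(benzyloxy)-2,2-dimethyl-3-methylidene-2,3-dihydro-1-benzofuran-5-carbaldehyde | C=C1c2c(OCc3ccccc3)c(C=O)ccc2OC1(C)C | intermediate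
6 | 1-(2,4,6-trihydroxyphenyl)ethan-1-one | CC(=O)c1c(O)cc(O)cc1O | starting material
7 | 1-[2,4-bis(benzyloxy)-6-hydroxyphenyl]ethan-1-one | CC(=O)c1c(O)cc(OCc2ccccc2)cc1OCc1ccccc1 | intermediate
8 | (E)-3-[4-(benzyloxy)-2,2-dimethyl-3-methylidene-2,3-dihydro-1-benzofuran-5-yl]-1-[2,4-bis(benzyloxy)-6-hydroxyphenyl]prop-2-en-1-one | C=C1c2c(OCc3ccccc3)c(/C=C/C(=O)c3c(O)cc(OCc4ccccc4)cc3OCc3ccccc3)ccc2OC1(C)C | intermediate
9 | (E)-3-[5-(benzyloxy)-3,3-dimethoxy-2,2-dimethyl-3,4-dihydro-2H-chromen-6-yl]-1-[2,4-bis(benzyloxy)-6-hydroxyphenyl]prop-2-en-1-one | COC1(OC)Cc2c(OCc3ccccc3)c(/C=C/C(=O)c3c(O)cc(OCc4ccccc4)cc3OCc3ccccc3)ccc2OC1(C)C | intermediate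
10 | 1-[2,4-bis(benzyloxy)-6-hydroxyphenyl]-2-[5-(benzyloxy)-3,3-dimethoxy-2,2-dimethyl-3,4-dihydro-2H-chromen-6-yl]-3,3-dimethoxypropan-1-one (racemic) | COC(OC)C(C(=O)c1c(O)cc(OCc2ccccc2)cc1OCc1ccccc1)c1ccc2OC(C)(C)C(OC)(OC)Cc2c1OCc1ccccc1 | intermediate
11 | 5,7-bis(benzyloxy)-3-[5-(benzyloxy)-2,2-dimethyl-3-oxo-3,4-dihydro-2H-chromen-6-yl]-4H-chromen-4-one | CC1(C)Oc2ccc(-c3coc4cc(OCc5ccccc5)cc(OCc5ccccc5)c4c3=O)c(OCc3ccccc3)c2CC1=O | intermediate
12 | 5,7-bis(benzyloxy)-3-[(3S)-5-(benzyloxy)-3-hydroxy-2,2-dimethyl-3,4-dihydro-2H-chromen-6-yl]-4H-chromen-4-one | CC1(C)Oc2ccc(-c3coc4cc(OCc5ccccc5)cc(OCc5ccccc5)c4c3=O)c(OCc3ccccc3)c2C[C@@H]1O | intermediate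
13 | 5,7-dihydroxy-3-[(3S)-3,5-dihydroxy-2,2-dimethyl-3,4-dihydro-2H-chromen-6-yl]-4H-chromen-4-one | CC1(C)Oc2ccc(-c3coc4cc(O)cc(O)c4c3=O)c(O)c2C[C@@H]1O | target

**Count**

Total steps: 9. Longest linear sequence: 8 (steps 1, 2, 3, 4, 6, 7, 8, 9); step 5 is a one-step side branch.

**Steps most likely to fail**

Step 7. Two oxidative aryl shifts are asked of one substrate, so excess Tl(III) and the nitric acid it releases may over-oxidise the electron-rich rings, or the second shift may stall and leave mixtures. The fallback separates the two shifts. Setting out from 5, ring expansion alone with PhI(OH)OTs in MeOH/CH(OMe)3, followed by a brief wet-silica treatment that frees the aldehyde but leaves the α-alkoxy ketal, should give 5-(benzyloxy)-3,3-dimethoxy-2,2-dimethyl-3,4-dihydro-2H-chromene-6-carbaldehyde F1. Claisen–Schmidt condensation of F1 with 7 (KOH, EtOH) then gives the ketal chalcone 9 as an isolated compound. A single classical Tl(NO3)3/MeOH chalcone rearrangement takes 9 to 10, and aqueous HCl returns to the route at 11.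

Step 8. Facial discrimination may be insufficient because both flanks of the ketone are ring atoms, or borane may attack the pyrone. The fallback replaces catalyst control by resolution. Setting out from 11, NaBH4 (0.3 equiv, THF/EtOH, −30 °C) should give the racemic alcohol 5,7-bis(benzyloxy)-3-[5-(benzyloxy)-3-hydroxy-2,2-dimethyl-3,4-dihydro-2H-chromen-6-yl]-4H-chromen-4-one F2. Esterification with (S)-2-methoxy-2-phenylacetic acid (DCC, DMAP) gives the (3S)-chromanyl (S)-2-methoxy-2-phenylacetate F3 and its diastereomer, the (3R)-chromanyl (S)-2-methoxy-2-phenylacetate F4, to be separated by chromatography. Hydrolysis of F3 (LiOH, THF/H2O) returns to the route at 12.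

Step 4. Formate may reduce the aryl–palladium species before it adds to the alkyne, or Pd(0) may ionise the tertiary propargylic ether. The fallback changes the acceptor from alkyne to alkene. Setting out from 4, Lindlar semihydrogenation (H2, Pd/CaCO3/Pb, quinoline) should give 2-(benzyloxy)-3-iodo-4-[(2-methylbut-3-en-2-yl)oxy]benzaldehyde F5. A conventional intramolecular Heck reaction (Pd(OAc)2, n-Bu4NCl, K2CO3, DMF, 60 °C; 5-exo-trig insertion, then β-hydride elimination of the C3–H) closes the same ring and returns to the route at 5.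

**Further compounds**

F1 | step 7 | 5-(benzyloxy)-3,3-dimethoxy-2,2-dimethyl-3,4-dihydro-2H-chromene-6-carbaldehyde | COC1(OC)Cc2c(OCc3ccccc3)c(C=O)ccc2OC1(C)C
F2 | step 8 | rac-5,7-bis(benzyloxy)-3-[5-(benzyloxy)-3-hydroxy-2,2-dimethyl-3,4-dihydro-2H-chromen-6-yl]-4H-chromen-4-one | CC1(C)Oc2ccc(-c3coc4cc(OCc5ccccc5)cc(OCc5ccccc5)c4c3=O)c(OCc3ccccc3)c2CC1O
F3 | step 8 | (3S)-5-(benzyloxy)-6-[5,7-bis(benzyloxy)-4-oxo-4H-chromen-3-yl]-2,2-dimethyl-3,4-dihydro-2H-chromen-3-yl (2S)-2-methoxy-2-phenylacetate | CC1(C)Oc2ccc(-c3coc4cc(OCc5ccccc5)cc(OCc5ccccc5)c4c3=O)c(OCc3ccccc3)c2C[C@@H]1OC(=O)[C@@H](OC)c1ccccc1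
F4 | step 8 | (3R)-5-(benzyloxy)-6-[5,7-bis(benzyloxy)-4-oxo-4H-chromen-3-yl]-2,2-dimethyl-3,4-dihydro-2H-chromen-3-yl (2S)-2-methoxy-2-phenylacetate | CC1(C)Oc2ccc(-c3coc4cc(OCc5ccccc5)cc(OCc5ccccc5)c4c3=O)c(OCc3ccccc3)c2C[C@H]1OC(=O)[C@@H](OC)c1ccccc1
F5 | step 4 | 2-(benzyloxy)-3-iodo-4-[(2-methylbut-3-en-2-yl)oxy]benzaldehyde | O=Cc1ccc(OC(C)(C)C=C)c(I)c1OCc1ccccc1
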